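## Retrosynthetic overview

1. The 1,2-dioxane is the only ring and is closed last: the C6–O bond comes from a 3-hydroperoxy acid by chiral Brønsted acid-catalysed addition of the OOH group to a C6 1,1-disubstituted alkene (sets C6).
2. The C3–OO bond comes from amine-catalysed conjugate peroxidation of an (E)-enal (sets C3); the aldehyde is oxidised to the acid in the same flask.
3. The C6 methylidene comes from a C6 ketone (Wittig). The ketone comes from hepta-2,5-dien-4-one by two diol-catalysed conjugate alkenylations: the C3–C4 bond sets C4, and the C8–C9 bond sets C8 and joins the two halves.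
4. The C9–C14 alkenylboronic acid comes from boron-Wittig homologation of (S)-3-methyl-5-phenylpent-4-enal, itself made by iminium-catalysed addition of a styryltrifluoroborate to crotonaldehyde (first stereocentre, C12).

Assumption: the catalyst antipodes named are those predicted by the accepted stereomodels (the face attacked is stated in each step); if a model fails on a given substrate, the mirror-image catalyst is used with no other change. All starting materials are taken to be catalogue compounds.

## Route

Step 1
Reactants: 1 (E)-but-2-enal (crotonaldehyde); 2 potassium trifluoro[(E)-2-phenylethenyl]borate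
Product: 3 (3S,4E)-3-methyl-5-phenylpent-4-enal
Conditions: (2R,5R)-5-benzyl-2-tert-butyl-3-methylimidazolidin-4-one·HCl (20 mol %), HF (1 equiv), DME, −20 °C
Reagents that add atoms: none
Why: Iminium-ion organocatalysis (conjugate vinylation of an enal by a vinyltrifluoroborate, a Friedel–Crafts-type addition): the benzyl and tert-butyl groups shield one face of the (E)-iminium of 1, so the styryl group adds to the Si face of the β-carbon and sets 3S, the first stereocentre, from achiral materials.

Step 2
Reactants: 3 (3S,4E)-3-methyl-5-phenylpent-4-enal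
Product: 5 [(1E,4S,5E)-4-methyl-6-phenylhexa-1,5-dien-1-yl]boronic acid, via pinacol alkenylboronate 4 (not isolated)
Conditions: CH2(Bpin)2, lithium 2,2,6,6-tetramethylpiperidide (LiTMP), THF, −78 → 0 °C; then NaIO4, NH4OAc, acetone/H2O, rt
Reagents that add atoms: bis[(pinacolato)boryl]methane CC1(C)OB(CB2OC(C)(C)C(C)(C)O2)OC1(C)C; water O
Why: Boron-Wittig olefination (the lithiated geminal bis(boronate) adds to the aldehyde and syn B–O elimination gives the E-alkenylboronate), followed by periodate cleavage of the pinacol, which frees the boronic acid without touching the remote stereocentre.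

Step 3
Reactants: 6 (E)-but-2-enoyl chloride; 7 [(E)-prop-1-en-1-yl]boronic acid
Product: 8 (2E,5E)-hepta-2,5-dien-4-one
Conditions: Pd(PPh3)4 (3 mol %), Cs2CO3, toluene, 80 °C
Reagents that add atoms: none
Why: Acyl Suzuki–Miyaura coupling of an enoyl chloride with an alkenylboronic acid, which carries both E geometries through and gives the symmetrical cross-conjugated dienone in one step.

Step 4
Reactants: 9 2-[(E)-3,3-diethoxyprop-1-en-1-yl]-4,4,5,5-tetramethyl-1,3,2-dioxaborolane
Product: 10 [(E)-3,3-diethoxyprop-1-en-1-yl]boronic acid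
Conditions: NaIO4, NH4OAc, acetone/H2O, rt
Reagents that add atoms: water O
Why: Oxidative removal of pinacol (periodate cleaves the diol released on hydrolysis), run in neutral acetate buffer so that the diethyl acetal survives.

Step 5
Reactants: 8 (2E,5E)-hepta-2,5-dien-4-one; 10 [(E)-3,3-diethoxyprop-1-en-1-yl]boronic acid
Product: 11 (2E,6S,7E)-9,9-diethoxy-6-methylnona-2,7-dien-4-one
Conditions: (R)-3,3′-bis(pentafluorophenyl)-BINOL (20 mol %), Mg(OtBu)2 (10 mol %), 4 Å MS, toluene, 70 °C, dienone in threefold excess
Reagents that add atoms: none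
Why: Binaphthol-catalysed asymmetric conjugate alkenylation of an enone with a boronic acid: the diol exchanges onto boron, the boronate binds the s-cis enone carbonyl and passes the alkenyl group through a closed six-membered transition state to the Si face of the β-carbon, giving 6S (C4 of the target), while the excess of symmetrical dienone holds back double addition.

Step 6
Reactants: 11 (2E,6S,7E)-9,9-diethoxy-6-methylnona-2,7-dien-4-one; 5 [(1E,4S,5E)-4-methyl-6-phenylhexa-1,5-dien-1-yl]boronic acid
Product: 12 (2E,4S,8R,9E,12S,13E)-1,1-diethoxy-4,8,12-trimethyl-14-phenyltetradeca-2,9,13-trien-6-one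
Conditions: (S)-3,3′-bis(pentafluorophenyl)-BINOL (20 mol %), Mg(OtBu)2 (10 mol %), 4 Å MS, toluene, 70 °C, boronic acid in 1.5-fold excess
Reagents that add atoms: none
Why: The same diol-catalysed conjugate alkenylation with the mirror-image catalyst on the remaining propenyl ketone: alkenyl transfer to the Re face of the β-carbon sets C8 as R under catalyst control (the existing centres are too remote to interfere) and joins the two halves with all E alkenes intact.

Step 7
Reactants: 12 (2E,4S,8R,9E,12S,13E)-1,1-diethoxy-4,8,12-trimethyl-14-phenyltetradeca-2,9,13-trien-6-one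
Product: 14 (2E,4S,8R,9E,12S,13E)-4,8,12-trimethyl-6-methylidene-14-phenyltetradeca-2,9,13-trienal, via methylidene diethyl acetal 13 (not isolated)
Conditions: Ph3PCH3Br, KOtBu, THF, 0 °C → rt; then 1 M HCl, THF/H2O, 0 °C
Reagents that add atoms: methyltriphenylphosphonium bromide C[P+](c1ccccc1)(c1ccccc1)c1ccccc1.[Br-]; water O
Why: Wittig methylenation of an unhindered dialkyl ketone that has no α-stereocentre to epimerise, followed by acidic work-up that hydrolyses the allylic diethyl acetal to the (E)-enal.

Step 8
Reactants: 15 2,3-dimethylbut-2-ene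
Product: 16 2-methoxypropan-2-yl hydroperoxide
Conditions: O3, MeOH/CH2Cl2, −78 °C
Reagents that add atoms: ozone [O-][O+]=O; methanol CO
Why: Criegee ozonolysis in methanol: the carbonyl oxide from the tetrasubstituted alkene is trapped by methanol to give the α-methoxy hydroperoxide, an acid-removable hydrogen peroxide equivalent.

Step 9
Reactants: 14 (2E,4S,8R,9E,12S,13E)-4,8,12-trimethyl-6-methylidene-14-phenyltetradeca-2,9,13-trienal; 16 2-methoxypropan-2-yl hydroperoxide
Product: 18 (3S,4S,8R,9E,12S,13E)-3-[(2-methoxypropan-2-yl)peroxy]-4,8,12-trimethyl-6-methylidene-14-phenyltetradeca-9,13-dienoic acid, via peroxyketal aldehyde 17 (not isolated)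
Conditions: (S)-2-{bis[3,5-bis(trifluoromethyl)phenyl](trimethylsilyloxy)methyl}pyrrolidine (10 mol %), hydroperoxide in twofold excess, toluene, 0 °C; then NaClO2, NaH2PO4, 2-methylbut-2-ene (excess), t-BuOH/H2O, 0 °C
Reagents that add atoms: sodium chlorite [Na+].[O-]Cl=O
Why: Amine-catalysed asymmetric conjugate peroxidation of an enal (iminium activation, oxa-Michael addition of a hydroperoxide) in which the diaryl(silyloxy)methyl group blocks one face of the (E)-iminium, so the peroxide adds to the Re face of C3 and gives 3S under catalyst control next to the existing 4S centre, followed by Pinnick oxidation in the same flask (2-methylbut-2-ene keeps hypochlorous acid off the alkenes), which removes the aldehyde before the amine can turn it into the epoxy aldehyde or reverse the addition.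

Step 10
Reactants: 18 (3S,4S,8R,9E,12S,13E)-3-[(2-methoxypropan-2-yl)peroxy]-4,8,12-trimethyl-6-methylidene-14-phenyltetradeca-9,13-dienoic acid
Product: 19 (3S,4S,8R,9E,12S,13E)-3-hydroperoxy-4,8,12-trimethyl-6-methylidene-14-phenyltetradeca-9,13-dienoic acid
Conditions: AcOH/THF/H2O, rt
Reagents that add atoms: none
Why: Mild acid hydrolysis of the monoperoxyketal (loss of methanol, then collapse of the peroxy hemiketal to acetone), which frees the hydroperoxide without touching the C3–O bond or the 1,1-disubstituted alkene.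

Step 11
Reactants: 19 (3S,4S,8R,9E,12S,13E)-3-hydroperoxy-4,8,12-trimethyl-6-methylidene-14-phenyltetradeca-9,13-dienoic acid
Product: 20 2-[(3S,4S,6R)-4,6-dimethyl-6-[(2R,3E,6S,7E)-2,6-dimethyl-8-phenylocta-3,7-dien-1-yl]-1,2-dioxan-3-yl]acetic acid (target)
Conditions: enantiopure imidodiphosphorimidate Brønsted acid (IDPi, N-triflyl, 3,3′-aryl; 5 mol % of whichever enantiomer delivers 6R), CHCl3, 0 °C → rt
Reagents that add atoms: none
Why: Proposed new method: a confined chiral imidodiphosphorimidate acid protonates the 1,1-disubstituted alkene (the only one that gives a tertiary cation) while the hydroperoxide O–H, hydrogen-bonded to the counter-anion, adds in a concerted asynchronous 6-exo Markovnikov fashion inside the chiral pocket, so the catalyst rather than the almost unbiased chair (methyl versus CH2R on C6) chooses the alkene face and sets 6R while closing the 1,2-dioxane with C3 and C4 untouched; the closest known reaction type is the IDPi-catalysed asymmetric intramolecular hydroalkoxylation of unactivated 1,1-disubstituted alkenols, which has not been shown with a hydroperoxide nucleophile or for 1,2-dioxane formation.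

## Compound list

1 | (E)-but-2-enal (crotonaldehyde) | C/C=C/C=O | starting material
2 | potassium trifluoro[(E)-2-phenylethenyl]borate | [K+].F[B-](F)(F)/C=C/c1ccccc1 | starting material
3 | (3S,4E)-3-methyl-5-phenylpent-4-enal | C[C@H](/C=C/c1ccccc1)CC=O | intermediate
4 | 2-[(1E,4S,5E)-4-methyl-6-phenylhexa-1,5-dien-1-yl]-4,4,5,5-tetramethyl-1,3,2-dioxaborolane (pinacol alkenylboronate) | C[C@H](/C=C/c1ccccc1)C/C=C/B1OC(C)(C)C(C)(C)O1 | intermediate
5 | [(1E,4S,5E)-4-methyl-6-phenylhexa-1,5-dien-1-yl]boronic acid | C[C@H](/C=C/c1ccccc1)C/C=C/B(O)O | intermediate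
6 | (E)-but-2-enoyl chloride | C/C=C/C(=O)Cl | starting material
7 | [(E)-prop-1-en-1-yl]boronic acid | C/C=C/B(O)O | starting material
8 | (2E,5E)-hepta-2,5-dien-4-one | C/C=C/C(=O)/C=C/C | intermediate
9 | 2-[(E)-3,3-diethoxyprop-1-en-1-yl]-4,4,5,5-tetramethyl-1,3,2-dioxaborolane | CCOC(OCC)/C=C/B1OC(C)(C)C(C)(C)O1 | starting material
10 | [(E)-3,3-diethoxyprop-1-en-1-yl]boronic acid | CCOC(OCC)/C=C/B(O)O | intermediate
11 | (2E,6S,7E)-9,9-diethoxy-6-methylnona-2,7-dien-4-one | C/C=C/C(=O)C[C@H](C)/C=C/C(OCC)OCC | intermediate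
12 | (2E,4S,8R,9E,12S,13E)-1,1-diethoxy-4,8,12-trimethyl-14-phenyltetradeca-2,9,13-trien-6-one | C[C@H](/C=C/c1ccccc1)C/C=C/[C@H](C)CC(=O)C[C@H](C)/C=C/C(OCC)OCC | intermediate
13 | (2E,4S,8R,9E,12S,13E)-1,1-diethoxy-4,8,12-trimethyl-6-methylidene-14-phenyltetradeca-2,9,13-triene (methylidene diethyl acetal) | C[C@H](/C=C/c1ccccc1)C/C=C/[C@H](C)CC(=C)C[C@H](C)/C=C/C(OCC)OCC | intermediate
14 | (2E,4S,8R,9E,12S,13E)-4,8,12-trimethyl-6-methylidene-14-phenyltetradeca-2,9,13-trienal | C[C@H](/C=C/c1ccccc1)C/C=C/[C@H](C)CC(=C)C[C@H](C)/C=C/C=O | intermediate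
15 | 2,3-dimethylbut-2-ene | CC(C)=C(C)C | starting material
16 | 2-methoxypropan-2-yl hydroperoxide | COC(C)(C)OO | intermediate
17 | (3S,4S,8R,9E,12S,13E)-3-[(2-methoxypropan-2-yl)peroxy]-4,8,12-trimethyl-6-methylidene-14-phenyltetradeca-9,13-dienal (peroxyketal aldehyde) | C[C@H](/C=C/c1ccccc1)C/C=C/[C@H](C)CC(=C)C[C@H](C)[C@H](CC=O)OOC(C)(C)OC | intermediate
18 | (3S,4S,8R,9E,12S,13E)-3-[(2-methoxypropan-2-yl)peroxy]-4,8,12-trimethyl-6-methylidene-14-phenyltetradeca-9,13-dienoic acid | C[C@H](/C=C/c1ccccc1)C/C=C/[C@H](C)CC(=C)C[C@H](C)[C@H](CC(=O)O)OOC(C)(C)OC | intermediate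
19 | (3S,4S,8R,9E,12S,13E)-3-hydroperoxy-4,8,12-trimethyl-6-methylidene-14-phenyltetradeca-9,13-dienoic acid | C[C@H](/C=C/c1ccccc1)C/C=C/[C@H](C)CC(=C)C[C@H](C)[C@H](CC(=O)O)OO | intermediate
20 | 2-[(3S,4S,6R)-4,6-dimethyl-6-[(2R,3E,6S,7E)-2,6-dimethyl-8-phenylocta-3,7-dien-1-yl]-1,2-dioxan-3-yl]acetic acid | C[C@H](/C=C/c1ccccc1)C/C=C/[C@H](C)C[C@]1(C)C[C@H](C)[C@H](CC(=O)O)OO1 | target

## Step count and risks

Total steps: 11 (steps 3, 4 and 8 prepare the dienone, the acetal boronic acid and the hydroperoxide).
Longest linear sequence: 7 (steps 1, 2, 6, 7, 9, 10, 11; the branch 3 or 4, 5, 6, 7, 9, 10, 11 is equally long).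

**Risk 1, step 11 (the proposed new reaction).** A strong acid meets a secondary hydroperoxide (Hock-type cleavage is possible), and it must leave the styrene and the 1,2-disubstituted alkene alone. The free carboxylic acid could lactonise in competition, and the catalyst has to override an almost unbiased substrate at C6. The fallback uses known chemistry and sets out from 19. Cycloperoxymercuration with Hg(OAc)2 (cat. HClO4, CH2Cl2, 0 °C) gives acetoxy{[(3S,4S)-3-(carboxymethyl)-4-methyl-6-[(2R,3E,6S,7E)-2,6-dimethyl-8-phenylocta-3,7-dien-1-yl]-1,2-dioxan-6-yl]methyl}mercury F7 as both C6 epimers. Reductive demercuration (NaBH4, aqueous NaOH, 0 °C) then gives 20 together with its C6 epimer 2-[(3S,4S,6S)-4,6-dimethyl-6-[(2R,3E,6S,7E)-2,6-dimethyl-8-phenylocta-3,7-dien-1-yl]-1,2-dioxan-3-yl]acetic acid F8. The two are separated by HPLC and the route is rejoined at 20, with the ring formed under substrate control and separation instead of catalyst control.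

**Risk 2, step 6 (union of the halves).** A dialkyl propenyl ketone is outside the usual aryl-enone scope of diol-catalysed alkenylation, and the valuable boronic acid 5 cannot be used in large excess. The fallback reverses the order of the two alkenylations so that C8 is set by iminium catalysis, the reaction class of step 1. It sets out from 5. KHF2 in aqueous methanol gives potassium trifluoro[(1E,4S,5E)-4-methyl-6-phenylhexa-1,5-dien-1-yl]borate F3. Addition of F3 to crotonaldehyde 1 under the step 1 conditions, but with the (2S,5S) catalyst, gives (3R,4E,7S,8E)-3,7-dimethyl-9-phenylnona-4,8-dienal F4. Allylmagnesium bromide (THF, −78 °C) gives (6R,7E,10S,11E)-6,10-dimethyl-12-phenyldodeca-1,7,11-trien-4-ol F5 as a mixture at the carbinol carbon. Dess–Martin oxidation and DBU-mediated migration of the terminal alkene into conjugation give (2E,6R,7E,10S,11E)-6,10-dimethyl-12-phenyldodeca-2,7,11-trien-4-one F6. Diol-catalysed addition of a threefold excess of the cheap boronic acid 10 under the step 5 conditions ((R) catalyst) then sets C4 and rejoins the route at 12.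

**Risk 3, step 5 (mono-alkenylation of the dienone).** The cross-conjugated dienone can add twice or oligomerise under the warm, mildly basic conditions. The fallback replaces it with a simple enone and builds the second enone afterwards. It sets out from 10. The same diol-catalysed alkenylation on commercial (E)-pent-3-en-2-one gives (4S,5E)-7,7-diethoxy-4-methylhept-5-en-2-one F1. Kinetic deprotonation at the methyl group (lithium diisopropylamide, THF, −78 °C) and addition of acetaldehyde give the aldol (6S,7E)-9,9-diethoxy-2-hydroxy-6-methylnon-7-en-4-one F2 as a mixture at C2. Mesylation and elimination (MsCl, Et3N, then DBU) give the E-enone and rejoin the route at 11.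

## Further compounds

F1 | step 5 | (4S,5E)-7,7-diethoxy-4-methylhept-5-en-2-one | CC(=O)C[C@H](C)/C=C/C(OCC)OCC
F2 | step 5 | (6S,7E)-9,9-diethoxy-2-hydroxy-6-methylnon-7-en-4-one | CC(O)CC(=O)C[C@H](C)/C=C/C(OCC)OCC
F3 | step 6 | potassium trifluoro[(1E,4S,5E)-4-methyl-6-phenylhexa-1,5-dien-1-yl]borate | [K+].C[C@H](/C=C/c1ccccc1)C/C=C/[B-](F)(F)F
F4 | step 6 | (3R,4E,7S,8E)-3,7-dimethyl-9-phenylnona-4,8-dienal | C[C@H](/C=C/c1ccccc1)C/C=C/[C@H](C)CC=O
F5 | step 6 | (6R,7E,10S,11E)-6,10-dimethyl-12-phenyldodeca-1,7,11-trien-4-ol | C[C@H](/C=C/c1ccccc1)C/C=C/[C@H](C)CC(O)CC=C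
F6 | step 6 | (2E,6R,7E,10S,11E)-6,10-dimethyl-12-phenyldodeca-2,7,11-trien-4-one | C[C@H](/C=C/c1ccccc1)C/C=C/[C@H](C)CC(=O)/C=C/C
F7 | step 11 | acetoxy{[(3S,4S)-3-(carboxymethyl)-4-methyl-6-[(2R,3E,6S,7E)-2,6-dimethyl-8-phenylocta-3,7-dien-1-yl]-1,2-dioxan-6-yl]methyl}mercury | C[C@H](/C=C/c1ccccc1)C/C=C/[C@H](C)CC1(C[Hg]OC(C)=O)C[C@H](C)[C@H](CC(=O)O)OO1
F8 | step 11 | 2-[(3S,4S,6S)-4,6-dimethyl-6-[(2R,3E,6S,7E)-2,6-dimethyl-8-phenylocta-3,7-dien-1-yl]-1,2-dioxan-3-yl]acetic acid | C[C@H](/C=C/c1ccccc1)C/C=C/[C@H](C)C[C@@]1(C)C[C@H](C)[C@H](CC(=O)O)OO1
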